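**Assumption:** the SMILES has no stereocentre and no stereodescriptor, so the target is treated as achiral; indole–quinone rotamers are not specified and not controlled.

**Retrosynthetic overview**
- The target is the bis(O-methyl) ether of hinnuliquinone, so the last disconnection is O-methylation of the two vinylogous-acid OH groups.
- Key disconnection: both indole C3–quinone C bonds, made in one operation. The two enolic carbons of 2,5-dihydroxy-1,4-benzoquinone (normally nucleophilic) are turned into enolonium-type electrophiles as the bis(phenyliodonium) ylide and joined to the nucleophilic C3 of two 2-(1,1-dimethylallyl)indoles.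
- The indole comes from a Fischer synthesis with 3,3-dimethylpent-4-en-2-one, itself made by γ-selective acylation of prenylmagnesium chloride.
- Ring order: the pyrrole ring of each indole is the only ring built (Fischer); the benzene rings and the quinone ring are bought intact.

**Step 1**
Reactants: 1 1-chloro-3-methylbut-2-ene (prenyl chloride); 2 N-methoxy-N-methylacetamide
Product: 5 3,3-dimethylpent-4-en-2-one, via prenylmagnesium chloride 3 (not isolated), via chloromagnesium hemiaminal alkoxide 4 (not isolated)
Conditions: Mg turnings (2 equiv), THF, 0 °C, slow addition of 1 (1.3 equiv); then add to 2, THF, −78 °C → 0 °C; sat. aq. NH4Cl; distil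
Reagents that add atoms: none
Why: The allylic Grignard reagent attacks through its γ-carbon in a six-membered SE2' transition state to give the α,α-dimethylallyl ketone, and the chelated tetrahedral adduct prevents over-addition (Weinreb ketone synthesis).

**Step 2**
Reactants: 5 3,3-dimethylpent-4-en-2-one; 6 phenylhydrazine
Product: 8 2-(2-methylbut-3-en-2-yl)-1H-indole, via ketone phenylhydrazone 7 (not isolated)
Conditions: PhNHNH2 (1.05 equiv), AcOH (5 mol%), EtOH, 78 °C; evaporate; anhydrous ZnCl2 (3 equiv), xylenes, 140 °C
Reagents that add atoms: none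
Why: Fischer indole synthesis; the methyl group is the only enolisable α-position, so ene-hydrazine formation, [3,3]-shift and loss of NH3 can only give the 2-substituted, 3-unsubstituted indole, as pinacolone phenylhydrazone gives 2-tert-butylindole.

**Step 3**
Reactants: 9 2,5-dihydroxy-1,4-benzoquinone
Product: 10 2,5-dioxido-3,6-bis(phenyliodonio)-1,4-benzoquinone (bis-ylide)
Conditions: PhI(OAc)2 (2.1 equiv), CH2Cl2, rt, dark; filter, wash with Et2O, store cold
Reagents that add atoms: (diacetoxyiodo)benzene, CC(=O)O[I](OC(C)=O)c1ccccc1
Why: Ligand exchange of the acidic enolic C–H/O–H unit on PhI(OAc)2 with loss of AcOH gives the stabilised, insoluble phenyliodonium ylide at each enolic carbon, which is the standard formation of iodonium ylides from hydroxyquinones and 1,3-dicarbonyl compounds.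

**Step 4**
Reactants: 8 2-(2-methylbut-3-en-2-yl)-1H-indole (2.3 equiv); 10 bis-ylide
Product: 12 hinnuliquinone (2,5-dihydroxy-3,6-bis[2-(2-methylbut-3-en-2-yl)-1H-indol-3-yl]-1,4-benzoquinone), via mono-indolyl iodonium ylide 11 (not isolated)
Conditions: BF3·OEt2 (30 mol%), CH2Cl2, 0 °C → rt, dark, N2; aq. NaH2PO4 work-up
Reagents that add atoms: none
Why: Proposed new method: BF3 (later the acidic product itself) caps the oxido group of 10, so each ylide carbon becomes an α-iodonio-1,3-dicarbonyl (enolonium-type) electrophile; C3 of 8, its only free nucleophilic carbon and the site at which 2-tert-alkylindoles attack quinones, adds there and PhI leaves as a hypernucleofuge (addition–elimination or ligand coupling at trivalent iodine), with the lost C3–H proton ending on the quinone oxygen; the low temperature suppresses thermal ring contraction and aryl migration of the ylide and acid-mediated cyclisation onto the vinyl group; the closest known reactions are the BF3-mediated arylation of the phenyliodonium ylide of 2-hydroxy-1,4-naphthoquinone by electron-rich arenes and the Pd-catalysed coupling of hydroxyquinone iodonium ylides with arylstannanes, here extended to a two-fold coupling with a free N–H indole.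

**Step 5**
Reactants: 12 hinnuliquinone
Product: 13 2,5-dimethoxy-3,6-bis[2-(2-methylbut-3-en-2-yl)-1H-indol-3-yl]-1,4-benzoquinone (target)
Conditions: TMSCHN2 (2 M in hexanes, 3 equiv), CH2Cl2–MeOH 4:1, 0 °C → rt; AcOH quench
Reagents that add atoms: trimethylsilyldiazomethane, C[Si](C)(C)C=[N+]=[N-]
Why: Diazoalkane O-methylation of the two acidic vinylogous-carboxylic-acid OH groups; the indole N–H is far too weakly acidic to react and the fully substituted quinone ring and unactivated vinyl groups resist dipolar cycloaddition.

**Compound list**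
1 | 1-chloro-3-methylbut-2-ene (prenyl chloride) | CC(C)=CCCl | starting material
2 | N-methoxy-N-methylacetamide | CC(=O)N(C)OC | starting material
3 | prenylmagnesium chloride | CC(C)=CC[Mg]Cl | intermediate
4 | chloromagnesium 2-[methoxy(methyl)amino]-3,3-dimethylpent-4-en-2-olate (racemic) | CC(O[Mg]Cl)(N(C)OC)C(C)(C)C=C | intermediate
5 | 3,3-dimethylpent-4-en-2-one | CC(=O)C(C)(C)C=C | intermediate
6 | phenylhydrazine | NNc1ccccc1 | starting material
7 | 3,3-dimethylpent-4-en-2-one phenylhydrazone (E/Z not relevant) | CC(=NNc1ccccc1)C(C)(C)C=C | intermediate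
8 | 2-(2-methylbut-3-en-2-yl)-1H-indole | C=CC(C)(C)c1cc2ccccc2[nH]1 | intermediate
9 | 2,5-dihydroxy-1,4-benzoquinone | O=C1C=C(O)C(=O)C=C1O | starting material
10 | 2,5-dioxido-3,6-bis(phenyliodonio)-1,4-benzoquinone | [O-]C1=C([I+]c2ccccc2)C(=O)C([O-])=C([I+]c2ccccc2)C1=O | intermediate
11 | 5-hydroxy-6-[2-(2-methylbut-3-en-2-yl)-1H-indol-3-yl]-2-oxido-3-(phenyliodonio)-1,4-benzoquinone | [O-]C1=C([I+]c2ccccc2)C(=O)C(O)=C(c2c(C(C)(C)C=C)[nH]c3ccccc23)C1=O | intermediate
12 | hinnuliquinone, 2,5-dihydroxy-3,6-bis[2-(2-methylbut-3-en-2-yl)-1H-indol-3-yl]-1,4-benzoquinone | C=CC(C)(C)c1[nH]c2ccccc2c1C1=C(O)C(=O)C(c2c(C(C)(C)C=C)[nH]c3ccccc23)=C(O)C1=O | intermediate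
13 | 2,5-dimethoxy-3,6-bis[2-(2-methylbut-3-en-2-yl)-1H-indol-3-yl]-1,4-benzoquinone | C=CC(C)(C)c1[nH]c2ccccc2c1C1=C(OC)C(=O)C(c2c(C(C)(C)C=C)[nH]c3ccccc23)=C(OC)C1=O | target

**Total step count:** 5.
**Longest linear sequence:** 4 steps (steps 1, 2, 4, 5); step 3 is a one-step side branch.

**Three steps most likely to fail**

Step 4 (two-fold coupling of the bis-ylide) is the main risk. Possible failures are oxidation of the indole by trivalent iodine, phenyl transfer in place of quinonyl transfer, a stop at the mono-adduct, or acid-induced cyclisation onto the vinyl group. The fallback sets out from indole 8 and returns at 12. Indole 8 is condensed with 2,5-dichloro-1,4-benzoquinone in THF/AcOH with a little HCl, and the hydroquinone adducts are re-oxidised with DDQ. This gives 2,5-dichloro-3,6-bis[2-(2-methylbut-3-en-2-yl)-1H-indol-3-yl]-1,4-benzoquinone F1. Its two vinylogous acid chlorides are hydrolysed with 10% aq. NaOH in MeOH at reflux, and acidification gives hinnuliquinone 12.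

Step 2 (Fischer indolisation) may fail because the hindered hydrazone forms slowly or the tert-allyl group does not survive hot ZnCl2. The fallback sets out from ketone 5 and returns at 8. Ketone 5 is treated with LiN(i-Pr)2 and ClP(O)(OEt)2 in THF at −78 °C to give diethyl 3,3-dimethylpenta-1,4-dien-2-yl phosphate F2. A further 2.2 equiv of LiN(i-Pr)2 eliminates it to 3,3-dimethylpent-4-en-1-yne F3. Sonogashira coupling with 2-iodoaniline (PdCl2(PPh3)2, CuI, Et3N) gives 2-(3,3-dimethylpent-4-en-1-yn-1-yl)aniline F4. KOt-Bu in NMP at rt then closes the pyrrole ring by 5-endo-dig hydroamination to give indole 8.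

Step 1 (Grignard acylation) may suffer from Wurtz coupling during Grignard formation or from some α-attack. The fallback sets out from chloride 1 and returns at 5. A Barbier reaction of 1 with acetaldehyde and Zn dust in THF/sat. aq. NH4Cl proceeds by γ-attack to give 3,3-dimethylpent-4-en-2-ol F5 (racemic). Oxidation with Dess–Martin periodinane in CH2Cl2 gives ketone 5.

**Further compounds**
F1 | step 4 | 2,5-dichloro-3,6-bis[2-(2-methylbut-3-en-2-yl)-1H-indol-3-yl]-1,4-benzoquinone | C=CC(C)(C)c1[nH]c2ccccc2c1C1=C(Cl)C(=O)C(c2c(C(C)(C)C=C)[nH]c3ccccc23)=C(Cl)C1=O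
F2 | step 2 | diethyl 3,3-dimethylpenta-1,4-dien-2-yl phosphate | C=C(OP(=O)(OCC)OCC)C(C)(C)C=C
F3 | step 2 | 3,3-dimethylpent-4-en-1-yne | C#CC(C)(C)C=C
F4 | step 2 | 2-(3,3-dimethylpent-4-en-1-yn-1-yl)aniline | Nc1ccccc1C#CC(C)(C)C=C
F5 | step 1 | 3,3-dimethylpent-4-en-2-ol (racemic) | CC(O)C(C)(C)C=C
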